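**Strategy.** The cyclohexene (C1–C6 of the 7-oxabicyclo[4.1.0]hept-3-ene) is cut at C3=C4. The plan rests on a hidden symmetry: C2 and C1′, the two carbinol carbons on the quaternary oxirane carbon C1, are both S. The precursor is therefore a spiro-oxirane whose C1 carries two identical (S)-vinylcarbinol arms (from L-arabinitol, tied as a silylene), with the C5 carbinol and the 1,1-disubstituted C4 alkene on C6. In one pot, ruthenium metathesis closes the carbocycle with the only arm that lies cis to C5 on the oxirane O7–C1–C6, which makes C1 a stereocentre, and turns the untouched trans arm into the vinylboronate that receives the polyene.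

Key step: step 15

Remark (locants): ring atoms are numbered as in the target (C1 quaternary oxirane carbon, C2 CHOH, C3=C4, C5 CHOH, C6 oxirane CH, O7; side chain C1′–C12′).
Remark (stereo labels): in 13–17 the spiro carbon (future C1) bears two identical (S)-arms, is not a stereocentre and is written without a stereo label.
Remark (supply): compounds 1, 10, 15, 18 and 21 are taken as commercial.

**Step 1**
Reactants: 1 L-arabinitol
Product: 2 1,2:4,5-di-O-isopropylidene-L-arabinitol
Conditions: 2-methoxypropene, TsOH (cat.), DMF, 0 °C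
Reagents that add atoms: 2-methoxypropene, C=C(C)OC
Why: Kinetic acetalisation should protect the two terminal 1,2-diols and leave only O3 free; the two (S) carbinol centres of the C2-symmetric pentitol are carried unchanged into C2 and C1′ of the target.

**Step 2**
Reactants: 2 1,2:4,5-di-O-isopropylidene-L-arabinitol
Product: 3 3-O-(4-methoxybenzyl)-1,2:4,5-di-O-isopropylidene-L-arabinitol
Conditions: NaH, PMBCl, Bu4NI (cat.), DMF, 0 °C to rt
Reagents that add atoms: 4-methoxybenzyl chloride, COc1ccc(CCl)cc1
Why: Williamson etherification of the single free alkoxide masks O3, the oxygen that later becomes the ketone used for olefination.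

**Step 3**
Reactants: 3 3-O-PMB diacetonide
Product: 4 3-O-(4-methoxybenzyl)-L-arabinitol
Conditions: AcOH/H2O (4:1), 40 °C
Reagents that add atoms: none
Why: Acid-catalysed acetal hydrolysis should free both terminal diols while the PMB ether survives.

**Step 4**
Reactants: 4 3-O-(4-methoxybenzyl)-L-arabinitol
Product: 5 1,2:4,5-dianhydro-3-O-(4-methoxybenzyl)-L-arabinitol (bis-oxirane, both oxirane CH carbons S)
Conditions: PPh3, DIAD, CHCl3, reflux
Reagents that add atoms: none
Why: Double Mitsunobu cyclodehydration activates each primary hydroxyl as its oxyphosphonium ion and the neighbouring secondary oxygen closes the oxirane (3-exo-tet), so both carbinol centres keep their configuration.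

**Step 5**
Reactants: 5 bis-oxirane
Product: 6 (3S,5S)-4-[(4-methoxybenzyl)oxy]hepta-1,6-diene-3,5-diol
Conditions: Me3S+ I−, n-BuLi, THF, −10 °C to rt
Reagents that add atoms: trimethylsulfonium iodide, C[S+](C)C.[I-]
Why: Dimethylsulfonium methylide opens each terminal oxirane at CH2 and the betaine eliminates dimethyl sulfide (one-carbon homologation of epoxides to allylic alcohols), giving two (S)-vinylcarbinol arms without touching the stereocentres.

**Step 6**
Reactants: 6 diene diol
Product: 7 (4S,6S)-2,2-di-tert-butyl-4,6-diethenyl-5-[(4-methoxybenzyl)oxy]-1,3,2-dioxasilinane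
Conditions: tBu2Si(OTf)2, 2,6-lutidine, CH2Cl2, 0 °C
Reagents that add atoms: di-tert-butylsilyl bis(trifluoromethanesulfonate), CC(C)(C)[Si](OS(=O)(=O)C(F)(F)F)(OS(=O)(=O)C(F)(F)F)C(C)(C)C
Why: Silylene acetal formation on the 1,3-diol gives a six-membered ring that protects both arms at once and holds the two vinyl groups trans to each other.

**Step 7**
Reactants: 7 PMB ether
Product: 8 (4S,6S)-2,2-di-tert-butyl-4,6-diethenyl-1,3,2-dioxasilinan-5-ol
Conditions: DDQ, CH2Cl2/pH 7 buffer, 0 °C
Reagents that add atoms: none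
Why: Oxidative PMB cleavage is selective for the electron-rich benzyl ether and should leave silylene and alkenes intact.

**Step 8**
Reactants: 8 alcohol
Product: 9 (4S,6S)-2,2-di-tert-butyl-4,6-diethenyl-1,3,2-dioxasilinan-5-one
Conditions: Dess–Martin periodinane, CH2Cl2, 0 °C to rt
Reagents that add atoms: none
Why: Dess–Martin oxidation under non-basic conditions should give the C2-symmetric ketone without enolising its doubly activated α-positions.

**Step 9**
Reactants: 9 ketone; 10 ethyl (triphenylphosphoranylidene)acetate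
Product: 11 ethyl 2-[(4S,6S)-2,2-di-tert-butyl-4,6-diethenyl-1,3,2-dioxasilinan-5-ylidene]acetate
Conditions: toluene, 50 °C
Reagents that add atoms: none
Why: Wittig olefination of the activated α,α′-dioxygenated ketone with a neutral stabilised ylide installs C6 and C5; because the ketone is C2-symmetric, no E/Z isomers can arise.

**Step 10**
Reactants: 11 enoate
Product: 12 2-[(4S,6S)-2,2-di-tert-butyl-4,6-diethenyl-1,3,2-dioxasilinan-5-ylidene]ethan-1-ol
Conditions: DIBAL-H, CH2Cl2, −78 °C
Reagents that add atoms: none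
Why: 1,2-Reduction of the enoate gives the primary allylic alcohol needed for directed epoxidation.

**Step 11**
Reactants: 12 allylic alcohol
Product: 13 [(2S,4S,8S)-6,6-di-tert-butyl-4,8-diethenyl-1,5,7-trioxa-6-silaspiro[2.5]octan-2-yl]methanol
Conditions: Ti(OiPr)4 (cat.), L-(+)-DIPT (cat.), t-BuOOH, 4 Å MS, CH2Cl2, −20 °C
Reagents that add atoms: tert-butyl hydroperoxide, CC(C)(C)OO
Why: Sharpless asymmetric epoxidation under reagent control: L-(+)-tartrate should deliver oxygen to the face that makes the new oxirane CH centre (C6 of the target) S, as for other 3,3-disubstituted allylic alcohols.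

**Step 12**
Reactants: 13 epoxy alcohol
Product: 14 (2R,4S,8S)-6,6-di-tert-butyl-4,8-diethenyl-1,5,7-trioxa-6-silaspiro[2.5]octane-2-carbaldehyde
Conditions: Dess–Martin periodinane, CH2Cl2, 0 °C
Reagents that add atoms: none
Why: Dess–Martin oxidation of the primary epoxy alcohol gives the oxirane aldehyde, whose α-centre cannot epimerise (the descriptor changes only by priority).

**Step 13**
Reactants: 14 oxirane aldehyde; 15 2-bromoprop-2-en-1-ol
Product: 16 2-{(S)-[(2S,4S,8S)-6,6-di-tert-butyl-4,8-diethenyl-1,5,7-trioxa-6-silaspiro[2.5]octan-2-yl](hydroxy)methyl}prop-2-en-1-ol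
Conditions: CrCl2 (excess), NiCl2 (cat.), DMF, rt
Reagents that add atoms: none
Why: Nozaki–Hiyama–Kishi coupling tolerates oxirane, silylene and free OH; Felkin–Anh addition anti to the oxirane C–O bond, reinforced by the arm cis to the formyl group, should give the anti (erythro) S carbinol, C5 of the target.

**Step 14**
Reactants: 16 diol
Product: 17 2-{(S)-[(2S,4S,8S)-6,6-di-tert-butyl-4,8-diethenyl-1,5,7-trioxa-6-silaspiro[2.5]octan-2-yl](hydroxy)methyl}prop-2-en-1-yl acetate
Conditions: AcCl (1.05 equiv), 2,4,6-collidine, CH2Cl2, −78 °C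
Reagents that add atoms: acetyl chloride, CC(=O)Cl
Why: Selective acylation of the primary allylic hydroxyl over the hindered secondary one at low temperature installs the acetate of the target.

**Step 15**
Reactants: 17 triene acetate; 18 isopropenylboronic acid pinacol ester
Product: 20 ring-closed (Z)-vinylboronate (boron trans to C1′; O2 and O1′ bridged by tBu2Si; spatial arrangement at C1, C2, C5, C6, C1′ as in 24), via ring-closed vinyl silylene 19 (not isolated)
Conditions: Grubbs II (5 mol %), CH2Cl2, 40 °C; then 18 (5 equiv), Hoveyda–Grubbs II (10 mol %), 45 °C, same pot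
Reagents that add atoms: none
Why: A ruthenium alkylidene formed at either vinyl group can reach the 1,1-disubstituted C4 alkene only from the arm that sits cis to C5 on the oxirane, so a ruthenacyclobutane/cycloreversion sequence closes the cyclohexene at C3=C4 with loss of ethylene, and the released catalyst then cross-metathesises the remaining vinyl group with 18. The closest known reaction types are ring-closing metathesis to trisubstituted cyclohexenes of carbasugars and cross-metathesis of terminal alkenes with 2-propenyl pinacol boronate. The six-membered ring is closed by metathesis at C3=C4 and can only be cis-fused to the oxirane, because a trans-fused 7-oxabicyclo[4.1.0]heptene is too strained. C1, which has two identical arms in 17, becomes a stereocentre whose configuration is dictated by the existing C6 oxirane centre through this cis-fusion; the boronate geometry (boron trans to C1′) should follow from the steric preference in the metallacycle. The step needs group selectivity between the two (S)-arms, secured by the oxirane geometry, and chemoselectivity against arm-to-arm closure to a cyclopentene, secured by the dioxasilinane, whose trans-disposed vinyl groups cannot be bridged by two carbons.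

**Step 16**
Reactants: 21 geranial
Product: 22 (1E,3E)-1-iodo-4,8-dimethylnona-1,3,7-triene
Conditions: CrCl2, CHI3, THF, 0 °C
Reagents that add atoms: iodoform, IC(I)I
Why: Takai olefination converts the aldehyde into the (E)-vinyl iodide via the gem-dichromium adduct, adding C4′ with E geometry.

**Step 17**
Reactants: 20 vinylboronate; 22 dienyl iodide
Product: 23 2-O,1′-O-(di-tert-butylsilanediyl) derivative of 24
Conditions: Pd(PPh3)4 (cat.), TlOEt, THF/H2O, rt
Reagents that add atoms: none
Why: Suzuki–Miyaura coupling joins C3′ and C4′ with retention of both alkene geometries; thallium ethoxide allows fast coupling at room temperature so that acetate, oxirane and silylene should survive.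

**Step 18**
Reactants: 23 silylene-protected tetraene
Product: 24 target, [(1R,2S,5S,6S)-2,5-dihydroxy-1-[(1S,2E,4E,6E)-1-hydroxy-3,7,11-trimethyldodeca-2,4,6,10-tetraen-1-yl]-7-oxabicyclo[4.1.0]hept-3-en-4-yl]methyl acetate
Conditions: TBAF, AcOH (1:1), THF, 0 °C to rt
Reagents that add atoms: none
Why: Fluoride cleaves the silylene acetal under buffered, near-neutral conditions that should spare the acetate, the oxirane and the acid-labile trienyl carbinol.

**Compound list**

1 | L-arabinitol, (2S,4S)-pentane-1,2,3,4,5-pentol | OC[C@H](O)C(O)[C@@H](O)CO | starting material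
2 | 1,2:4,5-di-O-isopropylidene-L-arabinitol, bis[(4S)-2,2-dimethyl-1,3-dioxolan-4-yl]methanol | CC1(C)OC[C@H](O1)C(O)[C@@H]2COC(C)(C)O2 | intermediate
3 | 3-O-(4-methoxybenzyl)-1,2:4,5-di-O-isopropylidene-L-arabinitol | CC1(C)OC[C@H](O1)C(OCc3ccc(OC)cc3)[C@@H]2COC(C)(C)O2 | intermediate
4 | 3-O-(4-methoxybenzyl)-L-arabinitol, (2S,4S) | OC[C@H](O)C(OCc1ccc(OC)cc1)[C@@H](O)CO | intermediate
5 | 1,2:4,5-dianhydro-3-O-(4-methoxybenzyl)-L-arabinitol, both oxirane CH carbons S | C1O[C@@H]1C(OCc2ccc(OC)cc2)[C@@H]1CO1 | intermediate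
6 | (3S,5S)-4-[(4-methoxybenzyl)oxy]hepta-1,6-diene-3,5-diol | C=C[C@H](O)C(OCc1ccc(OC)cc1)[C@@H](O)C=C | intermediate
7 | (4S,6S)-2,2-di-tert-butyl-4,6-diethenyl-5-[(4-methoxybenzyl)oxy]-1,3,2-dioxasilinane | C=C[C@H](O1)C(OCc2ccc(OC)cc2)[C@@H](O[Si]1(C(C)(C)C)C(C)(C)C)C=C | intermediate
8 | (4S,6S)-2,2-di-tert-butyl-4,6-diethenyl-1,3,2-dioxasilinan-5-ol | C=C[C@H](O1)C(O)[C@@H](O[Si]1(C(C)(C)C)C(C)(C)C)C=C | intermediate
9 | (4S,6S)-2,2-di-tert-butyl-4,6-diethenyl-1,3,2-dioxasilinan-5-one | C=C[C@H](O1)C(=O)[C@@H](O[Si]1(C(C)(C)C)C(C)(C)C)C=C | intermediate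
10 | ethyl (triphenylphosphoranylidene)acetate | CCOC(=O)C=P(c1ccccc1)(c1ccccc1)c1ccccc1 | starting material
11 | ethyl 2-[(4S,6S)-2,2-di-tert-butyl-4,6-diethenyl-1,3,2-dioxasilinan-5-ylidene]acetate | C=C[C@H](O1)C(=CC(=O)OCC)[C@@H](O[Si]1(C(C)(C)C)C(C)(C)C)C=C | intermediate
12 | 2-[(4S,6S)-2,2-di-tert-butyl-4,6-diethenyl-1,3,2-dioxasilinan-5-ylidene]ethan-1-ol | C=C[C@H](O1)C(=CCO)[C@@H](O[Si]1(C(C)(C)C)C(C)(C)C)C=C | intermediate
13 | [(2S,4S,8S)-6,6-di-tert-butyl-4,8-diethenyl-1,5,7-trioxa-6-silaspiro[2.5]octan-2-yl]methanol | C=C[C@H](O3)C1([C@@H](O[Si]3(C(C)(C)C)C(C)(C)C)C=C)O[C@H]1CO | intermediate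
14 | (2R,4S,8S)-6,6-di-tert-butyl-4,8-diethenyl-1,5,7-trioxa-6-silaspiro[2.5]octane-2-carbaldehyde | C=C[C@H](O3)C1([C@@H](O[Si]3(C(C)(C)C)C(C)(C)C)C=C)O[C@H]1C=O | intermediate
15 | 2-bromoprop-2-en-1-ol (2-bromoallyl alcohol) | OCC(Br)=C | starting material
16 | 2-{(S)-[(2S,4S,8S)-6,6-di-tert-butyl-4,8-diethenyl-1,5,7-trioxa-6-silaspiro[2.5]octan-2-yl](hydroxy)methyl}prop-2-en-1-ol | C=C[C@H](O3)C1([C@@H](O[Si]3(C(C)(C)C)C(C)(C)C)C=C)O[C@H]1[C@@H](O)C(=C)CO | intermediate
17 | 2-{(S)-[(2S,4S,8S)-6,6-di-tert-butyl-4,8-diethenyl-1,5,7-trioxa-6-silaspiro[2.5]octan-2-yl](hydroxy)methyl}prop-2-en-1-yl acetate | C=C[C@H](O3)C1([C@@H](O[Si]3(C(C)(C)C)C(C)(C)C)C=C)O[C@H]1[C@@H](O)C(=C)COC(C)=O | intermediate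
18 | 4,4,5,5-tetramethyl-2-(prop-1-en-2-yl)-1,3,2-dioxaborolane (isopropenyl-Bpin) | CC(=C)B1OC(C)(C)C(C)(C)O1 | starting material
19 | ring-closed vinyl silylene: 2-O,1′-O-(di-tert-butylsilanediyl) derivative of [2,5-dihydroxy-1-(1-hydroxyprop-2-en-1-yl)-7-oxabicyclo[4.1.0]hept-3-en-4-yl]methyl acetate, spatial arrangement at C1, C2, C5, C6, C1′ as in 24 | CC(=O)OCC1=C[C@H](O3)[C@@]2([C@@H](O[Si]3(C(C)(C)C)C(C)(C)C)C=C)O[C@H]2[C@H]1O | intermediate (not isolated)
20 | as 19, but C1′ carries a (Z)-2-(pinacolboryl)prop-1-enyl group (boron trans to C1′) | CC(=O)OCC1=C[C@H](O3)[C@@]2([C@@H](O[Si]3(C(C)(C)C)C(C)(C)C)/C=C(C)/B4OC(C)(C)C(C)(C)O4)O[C@H]2[C@H]1O | intermediate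
21 | geranial, (2E)-3,7-dimethylocta-2,6-dienal | O=C/C=C(\C)CCC=C(C)C | starting material
22 | (1E,3E)-1-iodo-4,8-dimethylnona-1,3,7-triene | I/C=C/C=C(\C)CCC=C(C)C | intermediate
23 | 2-O,1′-O-(di-tert-butylsilanediyl) derivative of 24 | CC(=O)OCC1=C[C@H](O3)[C@@]2([C@@H](O[Si]3(C(C)(C)C)C(C)(C)C)/C=C(C)/C=C/C=C(\C)CCC=C(C)C)O[C@H]2[C@H]1O | intermediate
24 | [(1R,2S,5S,6S)-2,5-dihydroxy-1-[(1S,2E,4E,6E)-1-hydroxy-3,7,11-trimethyldodeca-2,4,6,10-tetraen-1-yl]-7-oxabicyclo[4.1.0]hept-3-en-4-yl]methyl acetate | CC(=O)OCC1=C[C@H](O)[C@@]2([C@@H](O)/C=C(C)/C=C/C=C(\C)CCC=C(C)C)O[C@H]2[C@H]1O | target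

**Step count.** Total: 18 steps. Longest linear sequence: 17 steps (steps 1–15, 17, 18); step 16 is the side branch.

**Steps most likely to fail, each with a fallback**

Step 15 (ring closure with cross-metathesis): the second metathesis event may stall at the hindered, silylene-bound allylic position after the ring has closed, so that the catalyst is spent on homodimerising the boronate partner. The fallback sets out from 17. The ring closure is run alone (Grubbs II only) and the ring-closed vinyl silylene 19 is isolated. Its terminal vinyl group is cleaved chemoselectively (cat. OsO4, NaIO4, 2,6-lutidine, dioxane/H2O); the trisubstituted ring alkene carries three allylic C–O bonds and should react far more slowly. This gives the C1′ aldehyde F1. A chromium(II)-mediated boryl olefination of Takai–Utimoto type (CrCl2, LiI, 2-(1,1-dichloroethyl)-4,4,5,5-tetramethyl-1,3,2-dioxaborolane, THF) then converts F1 into vinylboronate 20, where the route is rejoined.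

Step 9 (olefination of the ketone): enolisation of the doubly activated α-positions by the ylide may outrun olefination, leading to epimerisation to the meso ketone or migration of the vinyl double bonds into conjugation. The fallback sets out from ketone 9. Addition of lithium ethoxyacetylide (ethoxyacetylene, n-BuLi, THF, −78 °C) gives the tertiary ethoxyalkynyl carbinol F2. Its Meyer–Schuster rearrangement under Lewis-acid catalysis (cat. Sc(OTf)3, CH2Cl2/EtOH, rt) delivers enoate 11, where the route is rejoined.

Step 13 (addition to the oxirane aldehyde): facial discrimination between the Felkin–Anh and competing chelate transition states may be insufficient, giving both C5 epimers. The fallback sets out from acetate 17 obtained as the epimer mixture. Oxidation (Dess–Martin periodinane) gives the oxiranyl enone F3. Chelation-controlled 1,2-reduction with Zn(BH4)2 (Et2O, −20 °C), with hydride delivered to the zinc chelate of carbonyl and oxirane oxygens from the side away from the spiro carbon, should return 17 as the single anti epimer.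

**Further compounds**

F1 | step 15 | as 19 with a formyl group on C1′ in place of the vinyl group (C1′ aldehyde) | CC(=O)OCC1=C[C@H](O3)[C@@]2([C@@H](O[Si]3(C(C)(C)C)C(C)(C)C)C=O)O[C@H]2[C@H]1O
F2 | step 9 | (4S,6S)-2,2-di-tert-butyl-5-(ethoxyethynyl)-4,6-diethenyl-1,3,2-dioxasilinan-5-ol | C=C[C@H](O1)C(O)(C#COCC)[C@@H](O[Si]1(C(C)(C)C)C(C)(C)C)C=C
F3 | step 13 | 2-[(2R,4S,8S)-6,6-di-tert-butyl-4,8-diethenyl-1,5,7-trioxa-6-silaspiro[2.5]octane-2-carbonyl]prop-2-en-1-yl acetate | C=C[C@H](O3)C1([C@@H](O[Si]3(C(C)(C)C)C(C)(C)C)C=C)O[C@H]1C(=O)C(=C)COC(C)=O
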